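**Retrosynthetic overview**

- Target 15 ⇐ (3S)-5-O-benzyl isoflavanone 14 (BCl3) ⇐ cis-(3S,4S)-isoflavan-4-ol 13 (oxidation) ⇐ achiral pyrano-isoflavone 11 (asymmetric transfer hydrogenation with dynamic kinetic resolution sets C3).
- Ring D of 11 ⇐ phenol 6 + 3-methylbut-2-enal 7: boron-templated ortho-hydroxyalkylation, cycloreversion to an ortho-quinone methide, then oxa-6π electrocyclisation, which closes the pyran by forming the O4'–C(CH3)2 bond.
- Enabling feature: on ring B the free O4'–H sits next to the unsubstituted C5', which is para to the 2'-methoxy donor; PhB(OH)2 ties the aldehyde to O4' as a temporary 1,3,2-dioxaborinine ring. Ring C is held as the flat 4H-chromen-4-one (C2=C3), so no stereocentre exists during the hot step.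
- 6 ⇐ Suzuki–Miyaura coupling of 3-iodochromone 4 with boronate 5; 4 ⇐ acetophenone 1 by enaminone iodocyclisation.
- Ring order: ring A bought, ring C closed (step 2), ring B attached (step 3), ring D closed (step 4), ring C reduced and C3 set last (steps 5 to 7).

Key step: step 4

Remark on the chemistry: isoflavonoid numbering is used (rings A and C = chroman-4-one, ring B = pendant arene with primed locants, ring D = dimethylpyran with double-primed locants). The C3 descriptor of the target reads as (S). Compounds 1, 5 and 7 are taken as catalogue compounds.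

**Route**

Step 1
Reactants: 1 1-(2,6-dihydroxy-4-methoxyphenyl)ethan-1-one
Product: 2 1-[2-(benzyloxy)-6-hydroxy-4-methoxyphenyl]ethan-1-one
Conditions: BnBr (1.05 equiv), K2CO3, acetone, 56 °C
Reagents that add atoms: benzyl bromide, BrCc1ccccc1
Why: Williamson ether synthesis; once one hydroxyl is benzylated the other is locked in a hydrogen bond to the acetyl carbonyl and is much less nucleophilic, so monoalkylation of the symmetric diol should stop cleanly.

Step 2
Reactants: 2 1-[2-(benzyloxy)-6-hydroxy-4-methoxyphenyl]ethan-1-one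
Product: 4 5-(benzyloxy)-3-iodo-7-methoxy-4H-chromen-4-one, via enaminone 3 (not isolated)
Conditions: Me2NCH(OMe)2, 95 °C; concentrate; then iodine, CHCl3, 23 °C
Reagents that add atoms: N,N-dimethylformamide dimethyl acetal, COC(OC)N(C)C; iodine, [I][I]
Why: Condensation of the methyl ketone with the amide acetal gives enaminone 3, whose iodination at the α-carbon triggers 6-endo addition of the free phenol to the iminium carbon and loss of dimethylamine (iodine-induced enaminone cyclisation to a 3-iodochromone), which builds ring C.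

Step 3
Reactants: 4 5-(benzyloxy)-3-iodo-7-methoxy-4H-chromen-4-one; 5 3-methoxy-4-(4,4,5,5-tetramethyl-1,3,2-dioxaborolan-2-yl)phenol
Product: 6 5-(benzyloxy)-3-(4-hydroxy-2-methoxyphenyl)-7-methoxy-4H-chromen-4-one
Conditions: Pd(dppf)Cl2 (5 mol %), K2CO3, 1,4-dioxane/H2O, 80 °C
Reagents that add atoms: none
Why: Suzuki–Miyaura coupling; the vinylogous acyl iodide 4 should add readily to zerovalent palladium and the free phenol of 5 is tolerated under carbonate, so the C3–C1' bond is formed without extra protection.

Step 4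
Reactants: 6 5-(benzyloxy)-3-(4-hydroxy-2-methoxyphenyl)-7-methoxy-4H-chromen-4-one; 7 3-methylbut-2-enal
Product: 11 5-(benzyloxy)-7-methoxy-3-(7-methoxy-2,2-dimethyl-2H-chromen-6-yl)-4H-chromen-4-one, via boronate 8 (not isolated), via dioxaborinine 9 (not isolated), via quinone methide 10 (not isolated)
Conditions: PhB(OH)2 (1.2 equiv), EtCO2H (cat.), PhMe, 110 °C, Dean–Stark
Reagents that add atoms: none
Why: Phenol 6 is esterified by PhB(OH)2 to the aryl hydrogen phenylboronate 8, boron binds the aldehyde oxygen of 7 and delivers its carbonyl carbon to C5' through a six-membered transition state, and the benzylic alkoxide closes onto boron to give the temporary 1,3,2-dioxaborinine 9; at 110 °C this ring undergoes cycloreversion with loss of phenylboroxine to the ortho-quinone methide 10, whose 1-oxatriene (O4'=C4'–C5'=C4''–C3''=C2'') closes by a thermally allowed disrotatory oxa-6π electrocyclisation that forms the O4'–C2''(CH3)2 bond and restores the aromaticity of ring B. The closest known reaction type is the phenylboronic acid-mediated condensation of phenols with α,β-unsaturated aldehydes to 2H-chromenes. Two rings are closed: the transient dioxaborinine by polar B–O bond formation after the templated ortho C–C bond formation, and ring D pericyclically (6π electrocyclisation, no ionic ring closure and hence no Baldwin constraint). No stereocentre is created. The step needs site- and regioselectivity: only ring B carries a free hydroxyl to bind boron (O5 is benzylated), the tether confines C–C bond formation to the carbons ortho to O4', and of these C5' is para to the 2'-methoxy donor and unhindered whereas C3' is wedged between two oxygen substituents, in line with the analogous annulation of 3-methoxyphenol, which is known to give the 7-methoxy chromene. The chromen-4-one of ring C has neither a stereocentre nor an enolisable C3–H and should pass the hot, weakly acidic medium unchanged.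

Step 5
Reactants: 11 5-(benzyloxy)-7-methoxy-3-(7-methoxy-2,2-dimethyl-2H-chromen-6-yl)-4H-chromen-4-one
Product: 13 (3S,4S)-5-(benzyloxy)-7-methoxy-3-(7-methoxy-2,2-dimethyl-2H-chromen-6-yl)chroman-4-ol, via racemic isoflavanone 12 (not isolated)
Conditions: RuCl(p-cymene)[(S,S)-TsDPEN] (5 mol %), HCO2H/Et3N (1:2), EtOAc, 40 °C
Reagents that add atoms: none
Why: Domino asymmetric transfer hydrogenation (Noyori type): the ruthenium hydride first reduces the C2=C3 bond of the chromenone in a 1,4-sense to racemic 12, whose C3 epimerises rapidly in the amine-rich medium, and the (S,S)-catalyst should then reduce the (3S)-ketone faster from the face anti to the C3 aryl group (dynamic kinetic resolution), so that catalyst control sets C4 as (S) and the anti hydride delivery fixes C3 as (S) in the cis-alcohol, while the non-polarised C3''=C4'' alkene of ring D is left alone and any trans isomer (which would carry 3R) is removed by chromatography.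

Step 6
Reactants: 13 (3S,4S)-5-(benzyloxy)-7-methoxy-3-(7-methoxy-2,2-dimethyl-2H-chromen-6-yl)chroman-4-ol
Product: 14 (3S)-5-(benzyloxy)-7-methoxy-3-(7-methoxy-2,2-dimethyl-2H-chromen-6-yl)chroman-4-one
Conditions: Dess–Martin periodinane, NaHCO3, CH2Cl2, 0 °C
Reagents that add atoms: none
Why: Dess–Martin oxidation of the benzylic alcohol under bicarbonate-buffered, non-enolising conditions removes the auxiliary C4 stereocentre and should leave the C3 configuration set in step 5 untouched.

Step 7
Reactants: 14 (3S)-5-(benzyloxy)-7-methoxy-3-(7-methoxy-2,2-dimethyl-2H-chromen-6-yl)chroman-4-one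
Product: 15 (3S)-5-hydroxy-7-methoxy-3-(7-methoxy-2,2-dimethyl-2H-chromen-6-yl)chroman-4-one
Conditions: BCl3 (1 M in CH2Cl2), C6HMe5, CH2Cl2, −78 °C; then H2O
Reagents that add atoms: none
Why: Lewis-acid ether cleavage directed by chelation of BCl3 between the C4 carbonyl and the peri O5 should remove only the benzyl group at −78 °C (the benzyl cation is trapped by pentamethylbenzene), sparing both methyl ethers, ring D and, in the absence of base, the C3 stereocentre.

**Compound list**

1 | 1-(2,6-dihydroxy-4-methoxyphenyl)ethan-1-one | CC(=O)c1c(O)cc(OC)cc1O | starting material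
2 | 1-[2-(benzyloxy)-6-hydroxy-4-methoxyphenyl]ethan-1-one | CC(=O)c1c(O)cc(OC)cc1OCc1ccccc1 | intermediate
3 | (E)-1-[2-(benzyloxy)-6-hydroxy-4-methoxyphenyl]-3-(dimethylamino)prop-2-en-1-one (enaminone) | CN(C)/C=C/C(=O)c1c(O)cc(OC)cc1OCc1ccccc1 | intermediate
4 | 5-(benzyloxy)-3-iodo-7-methoxy-4H-chromen-4-one | COc1cc(OCc2ccccc2)c2c(c1)occ(I)c2=O | intermediate
5 | 3-methoxy-4-(4,4,5,5-tetramethyl-1,3,2-dioxaborolan-2-yl)phenol | COc1cc(O)ccc1B1OC(C)(C)C(C)(C)O1 | starting material
6 | 5-(benzyloxy)-3-(4-hydroxy-2-methoxyphenyl)-7-methoxy-4H-chromen-4-one | COc1cc(OCc2ccccc2)c2c(c1)occ(-c1ccc(O)cc1OC)c2=O | intermediate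
7 | 3-methylbut-2-enal | CC(C)=CC=O | starting material
8 | aryl hydrogen phenylboronate of 6, ArO–B(OH)Ph at O4' (boronate) | COc1cc(OCc2ccccc2)c2c(c1)occ(-c1ccc(OB(O)c3ccccc3)cc1OC)c2=O | intermediate
9 | 5-(benzyloxy)-7-methoxy-3-[7-methoxy-4-(2-methylprop-1-en-1-yl)-2-phenyl-4H-1,3,2-benzodioxaborinin-6-yl]-4H-chromen-4-one (dioxaborinine, racemic at the benzylic carbon) | COc1cc(OCc2ccccc2)c2c(c1)occ(-c1cc3c(cc1OC)OB(c1ccccc1)OC3C=C(C)C)c2=O | intermediate
10 | 5-(benzyloxy)-7-methoxy-3-[(3Z)-6-methoxy-3-(3-methylbut-2-en-1-ylidene)-4-oxocyclohexa-1,5-dien-1-yl]-4H-chromen-4-one (ortho-quinone methide) | COc1cc(OCc2ccccc2)c2c(c1)occ(C1=C/C(=C/C=C(C)C)C(=O)C=C1OC)c2=O | intermediate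
11 | 5-(benzyloxy)-7-methoxy-3-(7-methoxy-2,2-dimethyl-2H-chromen-6-yl)-4H-chromen-4-one | COc1cc(OCc2ccccc2)c2c(c1)occ(-c1cc3c(cc1OC)OC(C)(C)C=C3)c2=O | intermediate
12 | racemic 5-(benzyloxy)-7-methoxy-3-(7-methoxy-2,2-dimethyl-2H-chromen-6-yl)chroman-4-one | COc1cc(OCc2ccccc2)c2c(c1)OCC(c1cc3c(cc1OC)OC(C)(C)C=C3)C2=O | intermediate
13 | (3S,4S)-5-(benzyloxy)-7-methoxy-3-(7-methoxy-2,2-dimethyl-2H-chromen-6-yl)chroman-4-ol (cis) | COc1cc(OCc2ccccc2)c2c(c1)OC[C@H](c1cc3c(cc1OC)OC(C)(C)C=C3)[C@@H]2O | intermediate
14 | (3S)-5-(benzyloxy)-7-methoxy-3-(7-methoxy-2,2-dimethyl-2H-chromen-6-yl)chroman-4-one | COc1cc(OCc2ccccc2)c2c(c1)OC[C@H](c1cc3c(cc1OC)OC(C)(C)C=C3)C2=O | intermediate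
15 | (3S)-5-hydroxy-7-methoxy-3-(7-methoxy-2,2-dimethyl-2H-chromen-6-yl)chroman-4-one | COc1cc(O)c2c(c1)OC[C@H](c1cc3c(cc1OC)OC(C)(C)C=C3)C2=O | target

**Step count and risks**

Total step count: 7. Longest linear sequence: 7 steps (1 to 15); 5 and 7 are bought and enter in steps 3 and 4.

Step 4 (key step). The templated C–C bond formation may be too slow on the hindered, only moderately activated ring B, so that self-condensation of the aldehyde wins, or attack may divide between C5' and C3'. The fallback sets out from 6 and uses a sigmatropic mechanism instead. Copper-catalysed O-alkylation of 6 with 3-chloro-3-methylbut-1-yne (DBU, CuCl2·2H2O, MeCN, 0 °C) should give the aryl 1,1-dimethylpropargyl ether F1. Heating F1 in PhNEt2 at 190 °C should trigger the aromatic propargyl Claisen shift to the allenyl cyclohexadienone F2, enolisation to the ortho-allenylphenol F3, and a [1,5]-hydrogen shift to the same quinone methide 10, which electrocyclises. The fallback comes back to the route at 11.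

Step 5. The 1,4-reduction may stall, the ketone reduction may be slow next to the peri benzyloxy group, or epimerisation at C3 may not keep pace with reduction, so that the dynamic kinetic resolution loses selectivity. The fallback sets out from 11. Conjugate reduction with LiBH(s-Bu)3 (THF, −78 °C) should give racemic 12, now isolated. Preparative HPLC on a chiral stationary phase then separates the enantiomers; the (3R)-ketone F4 is racemised with DBU in toluene and recycled. The fallback comes back to the route at 14.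

Step 7. Enolisation of the boron-chelated ketone during cleavage or quench may erode the C3 configuration, or the benzyl cation may be transferred to the electron-rich rings of the stereodefined material. The fallback sets out from 11 and moves the Lewis-acid step to the achiral stage. BCl3 with C6HMe5 at −78 °C should give the 5-hydroxy pyrano-isoflavone F5. TBSOTf with 2,6-lutidine then gives the silyl ether F6. The transfer hydrogenation of step 5 passes through the racemic silyl isoflavanone F7 to the cis-(3S,4S)-alcohol F8. Dess–Martin oxidation gives the (3S)-silyl ketone F9, and HF·pyridine in THF at 0 °C removes the silyl group without base. The fallback comes back to the route at 15.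

**Further compounds**

F1 | step 4 | 5-(benzyloxy)-7-methoxy-3-{2-methoxy-4-[(2-methylbut-3-yn-2-yl)oxy]phenyl}-4H-chromen-4-one | COc1cc(OCc2ccccc2)c2c(c1)occ(-c1ccc(OC(C)(C)C#C)cc1OC)c2=O
F2 | step 4 | 5-(benzyloxy)-7-methoxy-3-[6-methoxy-3-(3-methylbuta-1,2-dien-1-yl)-4-oxocyclohexa-1,5-dien-1-yl]-4H-chromen-4-one | COc1cc(OCc2ccccc2)c2c(c1)occ(C1=CC(C=C=C(C)C)C(=O)C=C1OC)c2=O
F3 | step 4 | 5-(benzyloxy)-3-[4-hydroxy-2-methoxy-5-(3-methylbuta-1,2-dien-1-yl)phenyl]-7-methoxy-4H-chromen-4-one | COc1cc(OCc2ccccc2)c2c(c1)occ(-c1cc(C=C=C(C)C)c(O)cc1OC)c2=O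
F4 | step 5 | (3R)-5-(benzyloxy)-7-methoxy-3-(7-methoxy-2,2-dimethyl-2H-chromen-6-yl)chroman-4-one | COc1cc(OCc2ccccc2)c2c(c1)OC[C@@H](c1cc3c(cc1OC)OC(C)(C)C=C3)C2=O
F5 | step 7 | 5-hydroxy-7-methoxy-3-(7-methoxy-2,2-dimethyl-2H-chromen-6-yl)-4H-chromen-4-one | COc1cc(O)c2c(c1)occ(-c1cc3c(cc1OC)OC(C)(C)C=C3)c2=O
F6 | step 7 | 5-[(tert-butyldimethylsilyl)oxy]-7-methoxy-3-(7-methoxy-2,2-dimethyl-2H-chromen-6-yl)-4H-chromen-4-one | COc1cc(O[Si](C)(C)C(C)(C)C)c2c(c1)occ(-c1cc3c(cc1OC)OC(C)(C)C=C3)c2=O
F7 | step 7 | racemic 5-[(tert-butyldimethylsilyl)oxy]-7-methoxy-3-(7-methoxy-2,2-dimethyl-2H-chromen-6-yl)chroman-4-one | COc1cc(O[Si](C)(C)C(C)(C)C)c2c(c1)OCC(c1cc3c(cc1OC)OC(C)(C)C=C3)C2=O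
F8 | step 7 | (3S,4S)-5-[(tert-butyldimethylsilyl)oxy]-7-methoxy-3-(7-methoxy-2,2-dimethyl-2H-chromen-6-yl)chroman-4-ol | COc1cc(O[Si](C)(C)C(C)(C)C)c2c(c1)OC[C@H](c1cc3c(cc1OC)OC(C)(C)C=C3)[C@@H]2O
F9 | step 7 | (3S)-5-[(tert-butyldimethylsilyl)oxy]-7-methoxy-3-(7-methoxy-2,2-dimethyl-2H-chromen-6-yl)chroman-4-one | COc1cc(O[Si](C)(C)C(C)(C)C)c2c(c1)OC[C@H](c1cc3c(cc1OC)OC(C)(C)C=C3)C2=O
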